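**Plan**

- Cuts: (a) the CH2–C(spiro) bond of the dihydrofuran, back to an ether methine C–H and a formyl-derived carbene on the tropone; (b) the tropone at its C(Me)–C(O) and C(CHO)–CH bonds, into a 3-oxidopyrylium ylide and an (E)-3-alkoxyacrolein; (c) the enol-ether O–CH= bond, to a cyclohexanol and propynal; (d) the methyl and three-carbon chain at the quaternary cyclohexane carbon, back to (S)-carvone.
- Forward: (S)-carvone gives the fully substituted cyclohexanol (steps 1–9), which is O-vinylated (10); a pyranone arm is made (11–14); the tropone ring is built on the enol ether by [5+2] cycloaddition and aromatisation (15); the dihydrofuran ring is closed last (17); fluoride then frees the acid and the tertiary alcohol (18).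
- Enabling feature: the spiro carbon is the ether carbon of the dihydrofuran (bonded to the ring oxygen, which sits on a tropone carbon), and the ring CH2 is bonded to the neighbouring tropone carbon. Before ring closure the spiro carbon is therefore a tertiary C–H next to oxygen, held 1,5 to a carbene carbon; C–H insertion closes the five-membered ring and makes the spiro centre.
- Stereochemistry: the hydroxyisopropyl-bearing carbon comes from (S)-carvone; the quaternary carbon from allylation anti to the isopropenyl group; the secondary methyl from equilibration to the equatorial epimer; the carbinol (later spiro) carbon from axial hydride delivery, then retention in the C–H insertion.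

Key step: step 17

Remark: 4-methylfuran-3-carboxylic acid and propynal are taken as catalogue compounds; the racemic carbinol centre of the furan arm and the new centres of the cycloadduct are all lost on aromatisation, so these compounds are carried as stereoisomer mixtures.

**Step 1**
Reactants: 1 (S)-(+)-carvone
Product: 3 trans-6-methylcarvone [(5S,6R)-2,6-dimethyl-5-(prop-1-en-2-yl)cyclohex-2-en-1-one], via lithium dienolate 2 (not isolated)
Conditions: LiN(i-Pr)2, THF, −78 °C; MeI, −78 → 0 °C
Reagents that add atoms: iodomethane, CI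
Why: Kinetic α′-deprotonation of the enone to the cross-conjugated dienolate and SN2 methylation should give mainly the trans isomer, and the configuration at this carbon is erased again by the enolisation of step 2 (enolate alkylation).

**Step 2**
Reactants: 3 trans-6-methylcarvone
Product: 5 (5R,6R)-2,6-dimethyl-6-(prop-2-en-1-yl)-5-(prop-1-en-2-yl)cyclohex-2-en-1-one, via lithium dienolate 4 (not isolated)
Conditions: LiN(i-Pr)2, THF, −78 °C; allyl bromide, −78 → 0 °C
Reagents that add atoms: allyl bromide, C=CCBr
Why: In this second α′-enolate alkylation the allyl halide should approach anti to the neighbouring isopropenyl group, which places allyl trans and methyl cis to it and so sets the quaternary centre (substrate-controlled enolate allylation).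

**Step 3**
Reactants: 5 allyl methyl carvone
Product: 7 (2R,3R,6S)-2,6-dimethyl-2-(prop-2-en-1-yl)-3-(prop-1-en-2-yl)cyclohexan-1-one, via lithium enolate 6 (not isolated)
Conditions: LiBH(s-Bu)3, THF, −78 °C; then NaOMe, MeOH, 25 °C
Reagents that add atoms: none
Why: The bulky borohydride should reduce the β-unsubstituted enone in the conjugate sense, and protonation with base equilibration of the only epimerisable centre should leave its methyl group equatorial, trans to the axial methyl of the quaternary carbon, because the other epimer suffers a syn-diaxial methyl/methyl contact.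

**Step 4**
Reactants: 7 allyl ketone
Product: 9 (2R,3R,6S)-2-(3-hydroxypropyl)-2,6-dimethyl-3-(prop-1-en-2-yl)cyclohexan-1-one, via catechol alkylboronate 8 (not isolated)
Conditions: catecholborane, RhCl(PPh3)3 (2 mol %), THF, 0 → 25 °C; then NaOH, H2O2, 0 °C
Reagents that add atoms: hydrogen peroxide, OO
Why: Rhodium-catalysed hydroboration and oxidation gives the anti-Markovnikov primary alcohol, and the monosubstituted allyl double bond should react much faster than the hindered 1,1-disubstituted isopropenyl group or the hindered ketone.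

**Step 5**
Reactants: 9 hydroxy ketone
Product: 11 3-[(1R,3S,6R)-1,3-dimethyl-2-oxo-6-(prop-1-en-2-yl)cyclohexyl]propanoic acid, via aldehyde 10 (not isolated)
Conditions: TEMPO (cat.), PhI(OAc)2, MeCN/H2O, 25 °C
Reagents that add atoms: water, O
Why: Nitroxyl-catalysed oxidation takes the primary alcohol through the aldehyde hydrate to the acid and should leave the ketone and the isopropenyl group untouched.

**Step 6**
Reactants: 11 keto acid
Product: 12 2-(trimethylsilyl)ethyl 3-[(1R,3S,6R)-1,3-dimethyl-2-oxo-6-(prop-1-en-2-yl)cyclohexyl]propanoate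
Conditions: Me3SiCH2CH2OH, EDC·HCl, DMAP, CH2Cl2, 25 °C
Reagents that add atoms: 2-(trimethylsilyl)ethanol, C[Si](C)(C)CCO
Why: Carbodiimide/DMAP esterification masks the acid as an ester that survives the basic and carbene steps and is later removed by fluoride together with the silyl ether.

**Step 7**
Reactants: 12 keto ester
Product: 14 2-(trimethylsilyl)ethyl 3-[(1R,3S,6S)-6-(2-hydroxypropan-2-yl)-1,3-dimethyl-2-oxocyclohexyl]propanoate, via tertiary hydroperoxide 13 (not isolated)
Conditions: Co(acac)2 (cat.), PhSiH3, O2 (1 atm), THF/i-PrOH, 25 °C; then PPh3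
Reagents that add atoms: dioxygen, O=O
Why: Mukaiyama hydration (hydrogen-atom transfer from a cobalt hydride, trapping of the tertiary radical by O2, reduction of the peroxide) should convert the isopropenyl group into the Markovnikov tertiary alcohol without touching ketone or ester, and no stereocentre is formed.

**Step 8**
Reactants: 14 tertiary alcohol
Product: 15 2-(trimethylsilyl)ethyl 3-[(1R,3S,6S)-1,3-dimethyl-2-oxo-6-{2-[(triethylsilyl)oxy]propan-2-yl}cyclohexyl]propanoate
Conditions: Et3SiOTf, 2,6-lutidine, CH2Cl2, −78 °C
Reagents that add atoms: triethylsilyl trifluoromethanesulfonate, CC[Si](CC)(CC)OS(=O)(=O)C(F)(F)F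
Why: The silyl triflate silylates the tertiary alcohol, so that only the secondary hydroxy group made in step 9 can add to propynal in step 10.

**Step 9**
Reactants: 15 silyl ether ketone
Product: 16 2-(trimethylsilyl)ethyl 3-[(1R,2R,3S,6S)-2-hydroxy-1,3-dimethyl-6-{2-[(triethylsilyl)oxy]propan-2-yl}cyclohexyl]propanoate
Conditions: NaBH4, CeCl3·7H2O, MeOH, −20 → 0 °C
Reagents that add atoms: none
Why: In this Luche-type reduction hydride should add axially, on the face away from the axial methyl of the quaternary carbon, to give the equatorial (R)-alcohol, trans to the neighbouring equatorial methyl.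

**Step 10**
Reactants: 16 cyclohexanol
Product: 17 (E)-3-alkoxyacrolein (2-(trimethylsilyl)ethyl ester, triethylsilyl ether; alkoxy = the alkoxy group of 16)
Conditions: propynal, DABCO (10 mol %), CH2Cl2, 0 °C
Reagents that add atoms: propynal, C#CC=O
Why: Amine-catalysed oxa-Michael addition of the alcohol to the ynal should give the (E)-β-alkoxy enal (a vinylogous formate), and the carbinol C–O bond is not touched, so its configuration is kept.

**Step 11**
Reactants: 18 4-methylfuran-3-carboxylic acid
Product: 20 2-(1-hydroxyethyl)-4-methylfuran-3-carboxylic acid (racemic), via dilithio furan 19 (not isolated)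
Conditions: LiN(i-Pr)2 (2.2 equiv), THF, −78 °C; CH3CHO; aq HCl
Reagents that add atoms: acetaldehyde, CC=O
Why: Carboxylate-directed lithiation should occur at the furan α-position next to the carboxylate, and the dianion adds to acetaldehyde to give a carbinol whose stereocentre is lost later.

**Step 12**
Reactants: 20 hydroxy acid
Product: 21 methyl 2-(1-hydroxyethyl)-4-methylfuran-3-carboxylate
Conditions: MeI, K2CO3, DMF, 25 °C
Reagents that add atoms: iodomethane, CI
Why: SN2 alkylation of the carboxylate gives the methyl ester under non-acidic conditions, which avoids lactonisation onto the neighbouring carbinol.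

**Step 13**
Reactants: 21 furyl carbinol
Product: 23 methyl 6-hydroxy-2,5-dimethyl-3-oxo-3,6-dihydro-2H-pyran-4-carboxylate (diastereomer mixture), via enedione 22 (not isolated)
Conditions: NBS, NaHCO3, THF/H2O, 0 °C
Reagents that add atoms: water, O
Why: In the Achmatowicz rearrangement the 2-furylcarbinol is opened oxidatively to the cis-enedione and the carbinol oxygen closes onto the aldehyde to give the 6-hydroxy-2H-pyran-3(6H)-one.

**Step 14**
Reactants: 23 hydroxypyranone
Product: 24 methyl 6-acetoxy-2,5-dimethyl-3-oxo-3,6-dihydro-2H-pyran-4-carboxylate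
Conditions: Ac2O, pyridine, DMAP (cat.), CH2Cl2, 0 °C
Reagents that add atoms: acetic anhydride, CC(=O)OC(C)=O
Why: Acetylation of the lactol hydroxy group installs the leaving group needed to release the 3-oxidopyrylium ylide.

**Step 15**
Reactants: 17 (E)-3-alkoxyacrolein and 24 acetoxypyranone
Product: 28 methyl 4-formyl-2,6-dimethyl-7-oxo-5-(alkoxy)cyclohepta-1,3,5-triene-1-carboxylate (alkoxy = the alkoxy group of 16), via oxidopyrylium ylide 25 (not isolated), via cycloadduct 26 (not isolated), via ketol acetate 27 (not isolated)
Conditions: 24 (3 equiv), Et3N, MeCN, 60 °C; then Ac2O, DBU, DMAP (cat.), 25 °C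
Reagents that add atoms: none
Why: Loss of acetate gives the 3-oxidopyrylium ylide, whose [5+2] cycloaddition to the push–pull alkene should follow the orientation known for enals and acrylates (ylide carbon next to the oxide to the β-carbon, here the alkoxy-bearing one, and the other ylide terminus to the formyl-bearing carbon), and the 8-oxabicyclo[3.2.1]octenone is then aromatised by E1cB opening of the oxygen bridge β to the formyl group, acetylation of the released tertiary ketol and a second elimination, a base-induced route from such cycloadducts to tropones that destroys all the new stereocentres.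

**Step 16**
Reactants: 28 tropone aldehyde
Product: 29 (E)-tosylhydrazone of 28
Conditions: TsNHNH2, MeOH, 25 °C
Reagents that add atoms: 4-methylbenzenesulfonohydrazide, Cc1ccc(cc1)S(=O)(=O)NN
Why: The aldehyde condenses with the sulfonyl hydrazide, and the weakly electrophilic tropone carbonyl should not compete.

**Step 17**
Reactants: 29 tosylhydrazone
Product: 32 triethylsilyl ether 2-(trimethylsilyl)ethyl ester of the target (spiro-dihydrofurotropone), via sodium salt 30 (not isolated), via diazo compound 31 (not isolated)
Conditions: NaH, THF, 0 °C; then Rh2(OAc)4 (2 mol %), BnEt3NCl (10 mol %), 1,4-dioxane, 45 °C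
Reagents that add atoms: none
Why: The sodium salt loses sulfinate on warming (Bamford–Stevens) to the diazo compound, which Rh2(OAc)4 turns into a rhodium carbene on the carbon attached to the tropone; this electrophilic carbon inserts into the C–H bond of the ether methine through a three-centre, hydride-transfer-like transition state. The closest known reaction type is the rhodium- or ruthenium-catalysed intramolecular C–H insertion of ortho-alkoxyaryl diazomethanes made from tosylhydrazones, which gives 2,3-dihydrobenzofurans, together with the insertion of diazoketone-derived carbenoids next to ether oxygen. The dihydrofuran ring closes in the 1,5-insertion mode, through a five-membered transition state that holds the carbene carbon, two tropone carbons, the oxygen and the methine carbon. The spiro stereocentre is set by retention: the new C–C bond takes the place of the axial hydrogen of the (R)-carbinol carbon fixed in step 9, so the oxygen stays equatorial and cis to the methyl of the quaternary carbon. The step needs site selectivity for this C–H bond over the more remote methine, methylene and methyl C–H bonds, which the activating ether oxygen and the five-membered transition state should secure, and it needs the carbene to form faster than the diazo group dimerises to the azine or cyclises onto the neighbouring tropone CH, which slow release of the diazo compound in the presence of the catalyst should secure.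

**Step 18**
Reactants: 32 protected spiro compound
Product: 33 target CNP0448476.3
Conditions: Bu4NF, THF, 0 → 25 °C; aq HCl to pH 4
Reagents that add atoms: none
Why: Fluoride cleaves the triethylsilyl ether and fragments the 2-(trimethylsilyl)ethyl ester in one non-acidic operation, which should spare the methyl ester and the acid-labile tertiary alkyl–oxygen bond of the vinylogous ester.

**Compound list**

1 | (S)-(+)-carvone | O=C1C(C)=CC[C@H](C(C)=C)C1 | starting material
2 | lithium dienolate of 1 (O–C1=C6) | [Li]OC1=C[C@@H](C(C)=C)CC=C1C | intermediate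
3 | (5S,6R)-2,6-dimethyl-5-(prop-1-en-2-yl)cyclohex-2-en-1-one (trans-6-methylcarvone) | O=C1C(C)=CC[C@H](C(C)=C)[C@H]1C | intermediate
4 | lithium dienolate of 3 (O–C1=C6) | [Li]OC1=C(C)[C@@H](C(C)=C)CC=C1C | intermediate
5 | (5R,6R)-2,6-dimethyl-6-(prop-2-en-1-yl)-5-(prop-1-en-2-yl)cyclohex-2-en-1-one | O=C1C(C)=CC[C@H](C(C)=C)[C@@]1(C)CC=C | intermediate
6 | lithium enolate from conjugate reduction of 5 | [Li]OC1=C(C)CC[C@H](C(C)=C)[C@@]1(C)CC=C | intermediate
7 | (2R,3R,6S)-2,6-dimethyl-2-(prop-2-en-1-yl)-3-(prop-1-en-2-yl)cyclohexan-1-one | O=C1[C@@H](C)CC[C@H](C(C)=C)[C@@]1(C)CC=C | intermediate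
8 | catechol boronate of the 3-(cyclohexyl)propyl chain of 7 | O=C1[C@@H](C)CC[C@H](C(C)=C)[C@@]1(C)CCCB2Oc3ccccc3O2 | intermediate
9 | (2R,3R,6S)-2-(3-hydroxypropyl)-2,6-dimethyl-3-(prop-1-en-2-yl)cyclohexan-1-one | O=C1[C@@H](C)CC[C@H](C(C)=C)[C@@]1(C)CCCO | intermediate
10 | 3-[(1R,3S,6R)-1,3-dimethyl-2-oxo-6-(prop-1-en-2-yl)cyclohexyl]propanal | O=C1[C@@H](C)CC[C@H](C(C)=C)[C@@]1(C)CCC=O | intermediate
11 | 3-[(1R,3S,6R)-1,3-dimethyl-2-oxo-6-(prop-1-en-2-yl)cyclohexyl]propanoic acid | O=C1[C@@H](C)CC[C@H](C(C)=C)[C@@]1(C)CCC(=O)O | intermediate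
12 | 2-(trimethylsilyl)ethyl 3-[(1R,3S,6R)-1,3-dimethyl-2-oxo-6-(prop-1-en-2-yl)cyclohexyl]propanoate | O=C1[C@@H](C)CC[C@H](C(C)=C)[C@@]1(C)CCC(=O)OCC[Si](C)(C)C | intermediate
13 | tertiary hydroperoxide from 12 (2-hydroperoxypropan-2-yl in place of isopropenyl) | O=C1[C@@H](C)CC[C@H](C(C)(C)OO)[C@@]1(C)CCC(=O)OCC[Si](C)(C)C | intermediate
14 | 2-(trimethylsilyl)ethyl 3-[(1R,3S,6S)-6-(2-hydroxypropan-2-yl)-1,3-dimethyl-2-oxocyclohexyl]propanoate | O=C1[C@@H](C)CC[C@H](C(C)(C)O)[C@@]1(C)CCC(=O)OCC[Si](C)(C)C | intermediate
15 | 2-(trimethylsilyl)ethyl 3-[(1R,3S,6S)-1,3-dimethyl-2-oxo-6-{2-[(triethylsilyl)oxy]propan-2-yl}cyclohexyl]propanoate | O=C1[C@@H](C)CC[C@H](C(C)(C)O[Si](CC)(CC)CC)[C@@]1(C)CCC(=O)OCC[Si](C)(C)C | intermediate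
16 | 2-(trimethylsilyl)ethyl 3-[(1R,2R,3S,6S)-2-hydroxy-1,3-dimethyl-6-{2-[(triethylsilyl)oxy]propan-2-yl}cyclohexyl]propanoate | O[C@@H]1[C@@H](C)CC[C@H](C(C)(C)O[Si](CC)(CC)CC)[C@@]1(C)CCC(=O)OCC[Si](C)(C)C | intermediate
17 | (E)-3-alkoxyprop-2-enal, alkoxy = the alkoxy group of 16 | O=C/C=C/O[C@@H]1[C@@H](C)CC[C@H](C(C)(C)O[Si](CC)(CC)CC)[C@@]1(C)CCC(=O)OCC[Si](C)(C)C | intermediate
18 | 4-methylfuran-3-carboxylic acid | Cc1cocc1C(=O)O | starting material
19 | lithium 2-lithio-4-methylfuran-3-carboxylate | [Li]c1occ(C)c1C(=O)O[Li] | intermediate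
20 | 2-(1-hydroxyethyl)-4-methylfuran-3-carboxylic acid (racemic) | CC(O)c1occ(C)c1C(=O)O | intermediate
21 | methyl 2-(1-hydroxyethyl)-4-methylfuran-3-carboxylate (racemic) | CC(O)c1occ(C)c1C(=O)OC | intermediate
22 | methyl 2-(1-formylethylidene)-4-hydroxy-3-oxopentanoate (cis-enedione; formyl and keto groups cis) | O=C/C(C)=C(C(=O)OC)\C(=O)C(C)O | intermediate
23 | methyl 6-hydroxy-2,5-dimethyl-3-oxo-3,6-dihydro-2H-pyran-4-carboxylate (diastereomer mixture) | CC1OC(O)C(C)=C(C(=O)OC)C1=O | intermediate
24 | methyl 6-acetoxy-2,5-dimethyl-3-oxo-3,6-dihydro-2H-pyran-4-carboxylate (diastereomer mixture) | CC1OC(OC(C)=O)C(C)=C(C(=O)OC)C1=O | intermediate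
25 | 4-(methoxycarbonyl)-2,5-dimethylpyrylium-3-olate | Cc1[o+]cc(C)c(C(=O)OC)c1[O-] | intermediate
26 | methyl 7-alkoxy-6-formyl-1,4-dimethyl-2-oxo-8-oxabicyclo[3.2.1]oct-3-ene-3-carboxylate (alkoxy as in 17; mixture at the new centres) | CC12OC(C(C)=C(C(=O)OC)C1=O)C(C=O)C2O[C@@H]1[C@@H](C)CC[C@H](C(C)(C)O[Si](CC)(CC)CC)[C@@]1(C)CCC(=O)OCC[Si](C)(C)C | intermediate
27 | methyl 6-acetoxy-5-alkoxy-4-formyl-2,6-dimethyl-7-oxocyclohepta-1,3-diene-1-carboxylate (alkoxy as in 17; mixture at the two sp3 ring carbons) | CC(=O)OC1(C)C(=O)C(C(=O)OC)=C(C)C=C(C=O)C1O[C@@H]2[C@@H](C)CC[C@H](C(C)(C)O[Si](CC)(CC)CC)[C@@]2(C)CCC(=O)OCC[Si](C)(C)C | intermediate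
28 | methyl 5-alkoxy-4-formyl-2,6-dimethyl-7-oxocyclohepta-1,3,5-triene-1-carboxylate (alkoxy as in 17) | COC(=O)c1c(C)cc(C=O)c(O[C@@H]2[C@@H](C)CC[C@H](C(C)(C)O[Si](CC)(CC)CC)[C@@]2(C)CCC(=O)OCC[Si](C)(C)C)c(C)c1=O | intermediate
29 | (E)-N-tosylhydrazone of 28 | COC(=O)c1c(C)cc(/C=N/NS(=O)(=O)c2ccc(C)cc2)c(O[C@@H]3[C@@H](C)CC[C@H](C(C)(C)O[Si](CC)(CC)CC)[C@@]3(C)CCC(=O)OCC[Si](C)(C)C)c(C)c1=O | intermediate
30 | sodium salt of 29 | [Na+].COC(=O)c1c(C)cc(/C=N/[N-]S(=O)(=O)c2ccc(C)cc2)c(O[C@@H]3[C@@H](C)CC[C@H](C(C)(C)O[Si](CC)(CC)CC)[C@@]3(C)CCC(=O)OCC[Si](C)(C)C)c(C)c1=O | intermediate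
31 | methyl 5-alkoxy-4-(diazomethyl)-2,6-dimethyl-7-oxocyclohepta-1,3,5-triene-1-carboxylate (alkoxy as in 17) | COC(=O)c1c(C)cc(C=[N+]=[N-])c(O[C@@H]2[C@@H](C)CC[C@H](C(C)(C)O[Si](CC)(CC)CC)[C@@]2(C)CCC(=O)OCC[Si](C)(C)C)c(C)c1=O | intermediate
32 | target protected as triethylsilyl ether (tertiary alcohol) and 2-(trimethylsilyl)ethyl ester (side-chain acid) | COC(=O)c1c(C)cc2c(c(C)c1=O)O[C@]1(C2)[C@@H](C)CC[C@H](C(C)(C)O[Si](CC)(CC)CC)[C@@]1(C)CCC(=O)OCC[Si](C)(C)C | intermediate
33 | CNP0448476.3 | COC(=O)c1c(C)cc2c(c(C)c1=O)O[C@]1(C2)[C@@H](C)CC[C@H](C(C)(C)O)[C@@]1(C)CCC(=O)O | target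

**Totals**

Total step count: 18. Longest linear sequence: 14 steps (steps 1–10 and 15–18); the pyranone arm is steps 11–14.

**Steps most likely to fail**

1. Step 17. The diazo compound may cyclise onto the neighbouring tropone CH (pyrazole formation) or couple to the azine before it reaches the catalyst, and the carbene may insert into more remote C–H bonds. The fallback sets out from aldehyde 28 and makes the same bond photochemically. Irradiation (λ ≥ 300 nm, benzene) should make the excited formyl oxygen abstract the ether methine hydrogen (Norrish–Yang type), and the 1,5-biradical should collapse to the protected 3-hydroxy spiro-dihydrofurotropone F1. Removal of the new hydroxy group (Et3SiH, BF3·OEt2, CH2Cl2, −78 °C, or a Barton–McCombie sequence) returns to the route at 32. The spiro configuration would then rest on radical recombination on the face from which the hydrogen was taken, which is less secure than the insertion.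

2. Step 15. The ylide may be consumed by dimerisation before it adds to the hindered, deactivated push–pull double bond, and in the elimination the terpenoid alkoxide may be expelled instead of the bridge oxygen. The fallback sets out from 24 and builds the tropone first from a small partner. Ylide 25 and an excess of (E)-3-methoxyacrolein give methyl 6-formyl-7-methoxy-1,4-dimethyl-2-oxo-8-oxabicyclo[3.2.1]oct-3-ene-3-carboxylate F2. The same base/Ac2O treatment gives methyl 4-formyl-5-methoxy-2,6-dimethyl-7-oxocyclohepta-1,3,5-triene-1-carboxylate F3. The potassium alkoxide of 16 (KN(SiMe3)2, THF, −78 → 0 °C) then displaces methoxide from the vinylogous ester carbon by addition–elimination, returning at 28.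

3. Step 10. The hindered, neopentyl-type secondary alcohol may add too slowly, so that propynal polymerises under amine catalysis. The fallback sets out from 16 and makes the enol ether by acid-catalysed exchange instead: 16 is heated with (E)-3-methoxyacrolein and pyridinium p-toluenesulfonate in toluene with removal of methanol (vinylogous transacetalisation), which returns directly at 17; no new compound arises (F0).

**Further compounds**

F1 | step 17 | 3-hydroxy derivative of 32 (hydroxy group on the dihydrofuran CH next to the spiro carbon; epimer mixture at that carbon) | COC(=O)c1c(C)cc2c(c(C)c1=O)O[C@]1(C2O)[C@@H](C)CC[C@H](C(C)(C)O[Si](CC)(CC)CC)[C@@]1(C)CCC(=O)OCC[Si](C)(C)C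
F2 | step 15 | methyl 6-formyl-7-methoxy-1,4-dimethyl-2-oxo-8-oxabicyclo[3.2.1]oct-3-ene-3-carboxylate | CC12OC(C(C)=C(C(=O)OC)C1=O)C(C=O)C2OC
F3 | step 15 | methyl 4-formyl-5-methoxy-2,6-dimethyl-7-oxocyclohepta-1,3,5-triene-1-carboxylate | COC(=O)c1c(C)cc(C=O)c(OC)c(C)c1=O
F0 | step 10 | none | none
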